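**Retrosynthetic overview** (ent-kaurane numbering: ring C = C8, C9, C11–C14; ring D = C8, C14, C13, C16, C15; ring A = C1–C5, C10)
1. The C15 acetate is added last (allylic oxidation, oxidation, exo-face reduction). The lactone is closed from a C6 ketone/C19 aldehyde made by Claisen-type union at C6–C7 of a bicyclic acetic acid (as its dianion) with a ring-A lactone.
2. Ring A (C4, C5, C10) comes from a Diels–Alder reaction of a (−)-menthol-derived 5-alkoxy-4-methylbutenolide with a 1-silyloxy-1-methylbutadiene.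
3. Rings C and D: a bicyclo[2.2.2]oct-5-en-2-one is turned into the bicyclo[3.2.1]oct-3-en-2-one by an acid-induced double 1,2-shift that forms C9–C11 and C8–C14 (breaking C8–C11 and C9–C14). The enabling feature is the β,γ-unsaturated ketone whose carbonyl C9 lies between the quaternary bridgehead C8 (carrying the C11=C12 etheno bridge) and the C14 methylene, with no oxygen on C15 or C7.
4. That cage comes from a guaiacol (from o-eugenol) by oxidative dearomatisation to a masked o-benzoquinone, intramolecular Diels–Alder reaction with tethered allyl alcohol, and SmI2 cleavage. The six arene carbons end up as C8, C9, C11, C12, C13, C14.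
5. Ring order: arene → bicyclo[2.2.2] cage → rings C and D (key step); ring A separately; lactone last.

Key step: step 7

Assumption: step 9 is written for the amine enantiomer whose salt with the (1S,5S)-acid is the less soluble one, and in step 10 the (5R)-acetal is taken to be the crystalline epimer, as in the parent 5-menthyloxyfuranone series; compounds 8–12 are racemic and are drawn as the enantiomer that is carried on.

Step 1
Reactants: 1 2-allyl-6-methoxyphenol (o-eugenol)
Product: 3 7-methoxy-2,3-dihydro-1-benzofuran-2-ol, via ozonide 2 (not isolated)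
Conditions: O3, CH2Cl2/MeOH, −78 °C; then Me2S, −78 °C to rt
Reagents that add atoms: ozone, [O-][O+]=O
Why: Ozonolysis of the terminal alkene outruns attack on the arene at −78 °C, and after reductive work-up the arylacetaldehyde should close onto the phenol as the cyclic hemiacetal.

Step 2
Reactants: 3 7-methoxy-2,3-dihydro-1-benzofuran-2-ol
Product: 4 7-methoxy-1-benzofuran-2(3H)-one
Conditions: Ag2CO3 on Celite, benzene, reflux
Reagents that add atoms: none
Why: Fétizon oxidation converts a lactol into the lactone under neutral conditions that leave the electron-rich ring alone.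

Step 3
Reactants: 4 7-methoxy-1-benzofuran-2(3H)-one
Product: 5 methyl (2-hydroxy-3-methoxyphenyl)acetate
Conditions: MeOH, H2SO4 (cat.), reflux
Reagents that add atoms: methanol, CO
Why: Acid-catalysed transesterification opens the activated aryl ester and frees the phenol needed for dearomatisation.

Step 4
Reactants: 5 methyl (2-hydroxy-3-methoxyphenyl)acetate; 6 allyl alcohol (prop-2-en-1-ol)
Product: 8 racemic methyl 2-(3-methoxy-2-oxo-4-oxatricyclo[4.3.1.0^3,7]dec-8-en-1-yl)acetate, via masked o-benzoquinone 7 (not isolated)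
Conditions: PhI(OAc)2, allyl alcohol/CH2Cl2, 0 °C to rt; then toluene, 110 °C
Reagents that add atoms: none
Why: Hypervalent-iodine oxidation of a 2-methoxyphenol in the presence of an alcohol gives the mixed o-quinone monoketal 7, whose tethered allyl group then adds across the dienone in an intramolecular Diels–Alder reaction; the short oxa-tether fixes the regiochemistry (terminal CH2 to the side-chain-bearing carbon C8, internal carbon to C13) and places the O–CH2 arm syn to the ketal bridge.

Step 5
Reactants: 8 racemic tricyclic keto ketal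
Product: 9 racemic methyl 2-[8-(hydroxymethyl)-2-oxobicyclo[2.2.2]oct-5-en-1-yl]acetate (CH2OH syn to the C2–C3 bridge)
Conditions: SmI2 (5 equiv), THF/MeOH, −78 °C to rt
Reagents that add atoms: none
Why: SmI2 reductively cleaves both C–O bonds alpha to the ketone (alpha-alkoxy ketone reduction), which turns C14 into CH2 and releases the tether as the hydroxymethyl group without touching a stereocentre.

Step 6
Reactants: 9 racemic hydroxy keto ester
Product: 10 racemic methyl 2-[8-(bromomethyl)-2-oxobicyclo[2.2.2]oct-5-en-1-yl]acetate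
Conditions: CBr4, PPh3, CH2Cl2, 0 °C
Reagents that add atoms: carbon tetrabromide, BrC(Br)(Br)Br
Why: The Appel reaction converts the primary alcohol into a bromide that is inert to the acid of step 7 and serves as the leaving group for step 8.

Step 7
Reactants: 10 racemic bromo keto ester
Product: 11 racemic methyl 2-[6-(bromomethyl)-2-oxobicyclo[3.2.1]oct-3-en-1-yl]acetate (CH2Br exo, syn to the one-carbon bridge)
Conditions: TfOH (3 equiv), CH2Cl2, 0 °C to rt
Reagents that add atoms: none
Why: O-Protonation of the C9 ketone makes the carbonyl carbon electrophilic towards the homoallylic C11=C12 bond; C11 shifts from the quaternary bridgehead C8 to C9 (1,2-alkenyl shift with π-participation), leaving a tertiary cation at C8, to which the C14 methylene then migrates from the carbinol carbon C9 (pinacol-type 1,2-alkyl shift), regenerating the carbonyl as the protonated conjugated enone. The closest known reaction type is the acid-catalysed rearrangement of bicyclo[2.2.2]octenones and -octadienones to bicyclo[3.2.1]octenones (Cargill-type rearrangement of β,γ-unsaturated ketones). The six-membered enone ring (C8, C9, C11, C12, C13, C14) is closed by the C9–C11 bond in a suprafacial 1,2-shift (3-exo attack of the alkene on the hydroxycarbenium ion, then cyclopropylcarbinyl opening), and the five-membered ring (C8, C14, C13, C16, C15) by the C8–C14 bond in a suprafacial 1,2-alkyl shift. The quaternary bridgehead C8 is the only stereocentre that is re-made; its configuration is dictated by the cage, because C13 and C16 are untouched and both shifts are suprafacial, so the configuration of 10 is carried into 11. The step needs alkenyl rather than alkyl migration first and C14 rather than hydride migration second: π-participation and the tertiary cation secure the first, and the deliberate absence of oxygen at C15 and C7 leaves the pinacol shift to the conjugated enone as the only exergonic exit. Ester and bromide are inert to TfOH.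

Step 8
Reactants: 11 racemic bromo enone ester
Product: 12 racemic 2-(6-methylidene-2-oxobicyclo[3.2.1]oct-3-en-1-yl)acetic acid
Conditions: KOt-Bu (5 equiv), H2O (2 equiv), THF, 0 °C to rt; aq. HCl work-up
Reagents that add atoms: water, O
Why: E2 elimination of the β-branched primary bromide gives the exocyclic alkene and the hydroxide formed from KOt-Bu and water saponifies the ester, while the enone survives because it has no enolisable position (quaternary C8, bridgehead C13).

Step 9
Reactants: 12 racemic acid; 13 1-phenylethylamine, whichever enantiomer crystallises with the (1S,5S)-acid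
Product: 15 2-[(1S,5S)-6-methylidene-2-oxobicyclo[3.2.1]oct-3-en-1-yl]acetic acid, via phenylethylammonium salt 14 (not isolated)
Conditions: EtOH/EtOAc, fractional crystallisation; then aq. HCl/EtOAc
Reagents that add atoms: none
Why: Classical resolution through diastereomeric ammonium salts should deliver the single enantiomer of the cage (C8, C13) before the fragments are joined.

Step 10
Reactants: 16 5-hydroxy-4-methylfuran-2(5H)-one; 17 (−)-menthol
Product: 18 (5R)-4-methyl-5-{[(1R,2S,5R)-5-methyl-2-(propan-2-yl)cyclohexyl]oxy}furan-2(5H)-one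
Conditions: camphorsulfonic acid (cat.), toluene, reflux (Dean–Stark); crystallisation from hexane with a trace of the acid
Reagents that add atoms: none
Why: Acid-catalysed acetalisation of the pseudo-acid gives both acetal epimers, which interconvert under the acid so that crystallisation should funnel the mixture into one diastereomer (crystallisation-induced asymmetric transformation).

Step 11
Reactants: 19 pent-4-en-2-one
Product: 20 triethyl{[(2Z)-penta-2,4-dien-2-yl]oxy}silane
Conditions: Et3SiOTf, Et3N, CH2Cl2, 0 °C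
Reagents that add atoms: triethylsilyl trifluoromethanesulfonate, CC[Si](CC)(CC)OS(=O)(=O)C(F)(F)F
Why: Soft enolisation removes the doubly activated (allylic and alpha to the ketone) proton and should give the conjugated silyl dienol ether mainly as the Z isomer (oxygen cis to the vinyl group).

Step 12
Reactants: 18 (5R)-menthyloxybutenolide; 20 silyloxydiene
Product: 21 (3R,3aR,7R,7aR)-3a,7-dimethyl-3-{[(1R,2S,5R)-5-methyl-2-(propan-2-yl)cyclohexyl]oxy}-7-[(triethylsilyl)oxy]-3a,4,7,7a-tetrahydro-2-benzofuran-1(3H)-one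
Conditions: toluene, BHT (cat.), 130 °C, sealed tube
Reagents that add atoms: none
Why: In this normal-demand Diels–Alder reaction the nucleophilic CH2 terminus of the diene bonds to the β-carbon of the butenolide (quaternary C4) and the oxygenated terminus to the α-carbon (C5); the diene adds anti to the menthyloxy group (absolute configuration) and the endo mode puts the outside methyl C20 cis to the lactone and the silyloxy group trans, which sets C4, C5 and C10.

Step 13
Reactants: 21 Diels–Alder adduct
Product: 22 (3R,3aR,7R,7aR)-3a,7-dimethyl-3-{[(1R,2S,5R)-5-methyl-2-(propan-2-yl)cyclohexyl]oxy}-7-[(triethylsilyl)oxy]hexahydro-2-benzofuran-1(3H)-one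
Conditions: H2 (1 atm), Rh/Al2O3, EtOAc, rt
Reagents that add atoms: none
Why: Heterogeneous hydrogenation saturates the disubstituted ring alkene, and rhodium on alumina is chosen to avoid hydrogenolysis of the allylic silyl ether.

Step 14
Reactants: 15 (1S,5S)-acid; 22 ring-A lactone
Product: 24 (1R,2R,3R)-3-hydroxy-1,3-dimethyl-2-{[(1S,5S)-6-methylidene-2-oxobicyclo[3.2.1]oct-3-en-1-yl]acetyl}cyclohexane-1-carbaldehyde, via beta-keto acid 23 (not isolated)
Conditions: LiN(i-Pr)2 (2.2 equiv), THF, −78 to 0 °C; 22, −78 to −30 °C; AcOH quench; then AcOH/THF/H2O, 45 °C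
Reagents that add atoms: none
Why: The carboxylic acid dianion is acylated at C7 by the lactone carbonyl C6 (Claisen-type condensation), and on acidification the hemiketal opens, the menthyl hemiacetal collapses to the C19 aldehyde, the β-keto acid loses CO2 and the tertiary silyl ether is hydrolysed; C5 keeps its configuration because enolisation between two quaternary carbons is slow.

Step 15
Reactants: 24 keto aldehyde
Product: 25 (3R,3aS,4R,7aR)-4,7a-dimethyl-3-{[(1S,5S)-6-methylidene-2-oxobicyclo[3.2.1]oct-3-en-1-yl]methyl}octahydro-2-benzofuran-1,4-diol (lactol, both anomers)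
Conditions: Me4NBH(OAc)3, MeCN/AcOH, −25 °C
Reagents that add atoms: none
Why: In this Evans–Saksena reduction the tertiary C10 hydroxyl binds boron and delivers hydride to the β-ketone from its own side, which gives the 1,3-anti relationship, that is (R) at C6; the enone is not touched by triacetoxyborohydride and the new hydroxyl closes onto the cis C19 aldehyde.

Step 16
Reactants: 25 lactol
Product: 26 (3R,3aS,4R,7aR)-4-hydroxy-4,7a-dimethyl-3-{[(1S,5S)-6-methylidene-2-oxobicyclo[3.2.1]oct-3-en-1-yl]methyl}hexahydro-2-benzofuran-1(3H)-one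
Conditions: TEMPO (cat.), PhI(OAc)2, CH2Cl2, rt
Reagents that add atoms: none
Why: The oxoammonium oxidation converts the lactol (and any over-reduced 1,4-diol) into the γ-lactone while the tertiary alcohol, enone and alkene stay inert.

Step 17
Reactants: 26 lactone
Product: 28 (3R,3aS,4R,7aR)-4-hydroxy-4,7a-dimethyl-3-{[(1S,5S)-6-methylidene-2,7-dioxobicyclo[3.2.1]oct-3-en-1-yl]methyl}hexahydro-2-benzofuran-1(3H)-one, via exo allylic alcohol 27 (not isolated)
Conditions: SeO2 (cat.), t-BuOOH, CH2Cl2, rt; then Dess–Martin periodinane, NaHCO3, CH2Cl2, 0 °C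
Reagents that add atoms: selenium dioxide, O=[Se]=O; tert-butyl hydroperoxide, CC(C)(C)OO
Why: The ene/[2,3]-sigmatropic allylic oxidation can only occur at C15 (bridgehead C13 cannot become an alkene carbon) and should give the exo alcohol, whose wrong configuration is erased by oxidation to the cross-conjugated ketone.

Step 18
Reactants: 28 enedione
Product: 29 (3R,3aS,4R,7aR)-4-hydroxy-3-{[(1R,5S,7R)-7-hydroxy-6-methylidene-2-oxobicyclo[3.2.1]oct-3-en-1-yl]methyl}-4,7a-dimethylhexahydro-2-benzofuran-1(3H)-one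
Conditions: NaBH4 (0.3 equiv), CeCl3·7H2O, MeOH, −78 °C
Reagents that add atoms: none
Why: In this Luche 1,2-reduction hydride should attack the C15 carbonyl from the open exo face (side of the one-carbon bridge), giving the endo alcohol (syn to the enone bridge) that the target requires, and with substoichiometric hydride the exposed five-ring carbonyl should react before the C9 carbonyl, which is shielded on both faces by the bridges.

Step 19
Reactants: 29 endo allylic alcohol
Product: 30 (1R,5S,7R)-1-{[(3R,3aS,4R,7aR)-4-hydroxy-4,7a-dimethyl-1-oxooctahydro-2-benzofuran-3-yl]methyl}-6-methylidene-2-oxobicyclo[3.2.1]oct-3-en-7-yl acetate (CNP0172716.1)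
Conditions: Ac2O, pyridine, DMAP (cat.), CH2Cl2, 0 °C to rt
Reagents that add atoms: acetic anhydride, CC(=O)OC(C)=O
Why: DMAP-catalysed acylation esterifies the secondary allylic alcohol, while the tertiary C10 hydroxyl is too hindered to react.

**Compound list**
1 | 2-allyl-6-methoxyphenol (o-eugenol) | C=CCc1cccc(OC)c1O | starting material
2 | 3-[(2-hydroxy-3-methoxyphenyl)methyl]-1,2,4-trioxolane (ozonide) | COc1cccc(CC2OCOO2)c1O | intermediate
3 | 7-methoxy-2,3-dihydro-1-benzofuran-2-ol | COc1cccc2CC(O)Oc12 | intermediate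
4 | 7-methoxy-1-benzofuran-2(3H)-one | COc1cccc2CC(=O)Oc12 | intermediate
5 | methyl (2-hydroxy-3-methoxyphenyl)acetate | COC(=O)Cc1cccc(OC)c1O | intermediate
6 | allyl alcohol | C=CCO | starting material
7 | methyl 2-[5-(allyloxy)-5-methoxy-6-oxocyclohexa-1,3-dien-1-yl]acetate (masked o-benzoquinone) | COC(=O)CC1=CC=CC(OC)(OCC=C)C1=O | intermediate
8 | methyl 2-(3-methoxy-2-oxo-4-oxatricyclo[4.3.1.0^3,7]dec-8-en-1-yl)acetate (racemate) | O=C1[C@]2(OC)OC[C@@H]3C[C@@]1(CC(=O)OC)C=C[C@H]23 | intermediate
9 | methyl 2-[8-(hydroxymethyl)-2-oxobicyclo[2.2.2]oct-5-en-1-yl]acetate (racemate) | OC[C@@H]1C[C@@]2(CC(=O)OC)C=C[C@@H]1CC2=O | intermediate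
10 | methyl 2-[8-(bromomethyl)-2-oxobicyclo[2.2.2]oct-5-en-1-yl]acetate (racemate) | BrC[C@@H]1C[C@@]2(CC(=O)OC)C=C[C@@H]1CC2=O | intermediate
11 | methyl 2-[6-(bromomethyl)-2-oxobicyclo[3.2.1]oct-3-en-1-yl]acetate (racemate) | BrC[C@H]1[C@@H]2C=CC(=O)[C@@](CC(=O)OC)(C2)C1 | intermediate
12 | 2-(6-methylidene-2-oxobicyclo[3.2.1]oct-3-en-1-yl)acetic acid (racemate) | C=C1[C@@H]2C=CC(=O)[C@@](CC(=O)O)(C2)C1 | intermediate
13 | 1-phenylethylamine (one enantiomer; configuration of the amine not encoded in the SMILES of 13 and 14) | CC(N)c1ccccc1 | starting material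
14 | 1-phenylethylammonium 2-[(1S,5S)-6-methylidene-2-oxobicyclo[3.2.1]oct-3-en-1-yl]acetate | C=C1[C@@H]2C=CC(=O)[C@@](CC(=O)[O-])(C2)C1.CC([NH3+])c1ccccc1 | intermediate
15 | 2-[(1S,5S)-6-methylidene-2-oxobicyclo[3.2.1]oct-3-en-1-yl]acetic acid | C=C1[C@@H]2C=CC(=O)[C@@](CC(=O)O)(C2)C1 | intermediate
16 | 5-hydroxy-4-methylfuran-2(5H)-one | CC1=CC(=O)OC1O | starting material
17 | (−)-menthol | C[C@@H]1CC[C@H]([C@@H](C1)O)C(C)C | starting material
18 | (5R)-4-methyl-5-{[(1R,2S,5R)-5-methyl-2-(propan-2-yl)cyclohexyl]oxy}furan-2(5H)-one | O=C1O[C@@H](O[C@@H]2C[C@H](C)CC[C@H]2C(C)C)C(C)=C1 | intermediate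
19 | pent-4-en-2-one | CC(=O)CC=C | starting material
20 | triethyl{[(2Z)-penta-2,4-dien-2-yl]oxy}silane | C=C/C=C(/C)O[Si](CC)(CC)CC | intermediate
21 | (3R,3aR,7R,7aR)-3a,7-dimethyl-3-(menthyloxy)-7-[(triethylsilyl)oxy]-3a,4,7,7a-tetrahydro-2-benzofuran-1(3H)-one | O=C1O[C@@H](O[C@@H]2C[C@H](C)CC[C@H]2C(C)C)[C@]3(C)CC=C[C@@](C)(O[Si](CC)(CC)CC)[C@H]13 | intermediate
22 | (3R,3aR,7R,7aR)-3a,7-dimethyl-3-(menthyloxy)-7-[(triethylsilyl)oxy]hexahydro-2-benzofuran-1(3H)-one | O=C1O[C@@H](O[C@@H]2C[C@H](C)CC[C@H]2C(C)C)[C@]3(C)CCC[C@@](C)(O[Si](CC)(CC)CC)[C@H]13 | intermediate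
23 | 3-[(1R,2R,6R)-2-formyl-2,6-dimethyl-6-(triethylsilyloxy)cyclohexyl]-2-[(1S,5S)-6-methylidene-2-oxobicyclo[3.2.1]oct-3-en-1-yl]-3-oxopropanoic acid | C=C1[C@@H]2C=CC(=O)[C@@](C(C(=O)O)C(=O)[C@@H]3[C@](C)(C=O)CCC[C@@]3(C)O[Si](CC)(CC)CC)(C2)C1 | intermediate
24 | (1R,2R,3R)-3-hydroxy-1,3-dimethyl-2-{[(1S,5S)-6-methylidene-2-oxobicyclo[3.2.1]oct-3-en-1-yl]acetyl}cyclohexane-1-carbaldehyde | C=C1[C@@H]2C=CC(=O)[C@@](CC(=O)[C@@H]3[C@](C)(C=O)CCC[C@@]3(C)O)(C2)C1 | intermediate
25 | (3R,3aS,4R,7aR)-4,7a-dimethyl-3-{[(1S,5S)-6-methylidene-2-oxobicyclo[3.2.1]oct-3-en-1-yl]methyl}octahydro-2-benzofuran-1,4-diol | C=C1[C@@H]2C=CC(=O)[C@@](C[C@H]3OC(O)[C@]4(C)CCC[C@@](C)(O)[C@H]34)(C2)C1 | intermediate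
26 | (3R,3aS,4R,7aR)-4-hydroxy-4,7a-dimethyl-3-{[(1S,5S)-6-methylidene-2-oxobicyclo[3.2.1]oct-3-en-1-yl]methyl}hexahydro-2-benzofuran-1(3H)-one | C=C1[C@@H]2C=CC(=O)[C@@](C[C@H]3OC(=O)[C@]4(C)CCC[C@@](C)(O)[C@H]34)(C2)C1 | intermediate
27 | (3R,3aS,4R,7aR)-4-hydroxy-3-{[(1R,5S,7S)-7-hydroxy-6-methylidene-2-oxobicyclo[3.2.1]oct-3-en-1-yl]methyl}-4,7a-dimethylhexahydro-2-benzofuran-1(3H)-one | C=C1[C@@H]2C=CC(=O)[C@@](C[C@H]3OC(=O)[C@]4(C)CCC[C@@](C)(O)[C@H]34)(C2)[C@H]1O | intermediate
28 | (3R,3aS,4R,7aR)-4-hydroxy-4,7a-dimethyl-3-{[(1S,5S)-6-methylidene-2,7-dioxobicyclo[3.2.1]oct-3-en-1-yl]methyl}hexahydro-2-benzofuran-1(3H)-one | C=C1[C@@H]2C=CC(=O)[C@@](C[C@H]3OC(=O)[C@]4(C)CCC[C@@](C)(O)[C@H]34)(C2)C1=O | intermediate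
29 | (3R,3aS,4R,7aR)-4-hydroxy-3-{[(1R,5S,7R)-7-hydroxy-6-methylidene-2-oxobicyclo[3.2.1]oct-3-en-1-yl]methyl}-4,7a-dimethylhexahydro-2-benzofuran-1(3H)-one | C=C1[C@@H]2C=CC(=O)[C@@](C[C@H]3OC(=O)[C@]4(C)CCC[C@@](C)(O)[C@H]34)(C2)[C@@H]1O | intermediate
30 | (1R,5S,7R)-1-{[(3R,3aS,4R,7aR)-4-hydroxy-4,7a-dimethyl-1-oxooctahydro-2-benzofuran-3-yl]methyl}-6-methylidene-2-oxobicyclo[3.2.1]oct-3-en-7-yl acetate (CNP0172716.1) | C=C1[C@@H]2C=CC(=O)[C@@](C[C@H]3OC(=O)[C@]4(C)CCC[C@@](C)(O)[C@H]34)(C2)[C@@H]1OC(C)=O | target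

**Step count:** 19 steps in total; longest linear sequence 15 steps (steps 1–9, then 14–19).

**Steps most likely to fail**

Step 14. The dianion may transfer a proton to, or add in conjugate fashion to, the enone of a second molecule faster than it attacks the hindered lactone carbonyl. The fallback sets out from 15: esterification with allyl bromide and K2CO3 gives allyl 2-[(1S,5S)-6-methylidene-2-oxobicyclo[3.2.1]oct-3-en-1-yl]acetate F1. Its lithium enolate (LiN(SiMe3)2, THF, −78 °C), formed under much milder conditions than the dianion, is acylated by 22 to the β-keto allyl ester F2. Pd(PPh3)4 (zerovalent palladium) with morpholine removes the allyl group with loss of CO2, and AcOH/THF/H2O removes the silyl group, which brings the route back at 24.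

Step 12. The β,β-disubstituted butenolide may be too unreactive, so that the silyl dienol ether isomerises or polymerises before cycloaddition. The fallback sets out from 20: cycloaddition with citraconic anhydride (doubly activated; regiochemistry then steric, anhydride endo) gives the racemic anhydride adduct F3. Hydrogenation over Rh/Al2O3 gives the saturated anhydride F4, and NaBH4 reduces the carbonyl next to the quaternary carbon to the racemic lactone F5. Acylation of the dianion of 15 with F5 as in step 14 gives, after decarboxylation and desilylation, the keto diol F6 as two diastereomers, because F5 is racemic. Evans–Saksena reduction gives the triol F7, and TEMPO/PhI(OAc)2 oxidative lactonisation, with chromatographic removal of the diastereomer built from the wrong ring-A enantiomer, brings the route back at 26.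

Step 18. Site selectivity between the two enone carbonyls (C9 against C15) may be poor, or the non-enolisable 1,3-dione may undergo retro-Claisen cleavage in methanol. The fallback sets out from 26: Luche reduction of its only ketone gives the allylic alcohol F8 (configuration at C9 immaterial), and TBSCl/imidazole gives the silyl ether F9. SeO2/t-BuOOH followed by Dess–Martin periodinane gives the 15-ketone F10, now the only ketone. Luche reduction from the exo face gives the endo alcohol F11, acetylation gives the acetate F12, HF·pyridine gives the allylic alcohol F13, and MnO2 oxidation of that allylic alcohol brings the route back at 30.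

**Further compounds**
F1 | step 14 | allyl 2-[(1S,5S)-6-methylidene-2-oxobicyclo[3.2.1]oct-3-en-1-yl]acetate | C=C1[C@@H]2C=CC(=O)[C@@](CC(=O)OCC=C)(C2)C1
F2 | step 14 | allyl 3-[(1R,2R,6R)-2-formyl-2,6-dimethyl-6-(triethylsilyloxy)cyclohexyl]-2-[(1S,5S)-6-methylidene-2-oxobicyclo[3.2.1]oct-3-en-1-yl]-3-oxopropanoate | C=C1[C@@H]2C=CC(=O)[C@@](C(C(=O)OCC=C)C(=O)[C@@H]3[C@](C)(C=O)CCC[C@@]3(C)O[Si](CC)(CC)CC)(C2)C1
F3 | step 12 | 3a,7-dimethyl-7-[(triethylsilyl)oxy]-3a,4,7,7a-tetrahydro-2-benzofuran-1,3-dione (racemate, cis-fused, methyl at C7 cis to the anhydride) | O=C1OC(=O)[C@]2(C)CC=C[C@@](C)(O[Si](CC)(CC)CC)[C@H]12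
F4 | step 12 | 3a,7-dimethyl-7-[(triethylsilyl)oxy]hexahydro-2-benzofuran-1,3-dione (racemate) | O=C1OC(=O)[C@]2(C)CCC[C@@](C)(O[Si](CC)(CC)CC)[C@H]12
F5 | step 12 | 3a,7-dimethyl-7-[(triethylsilyl)oxy]hexahydro-2-benzofuran-1(3H)-one (racemate) | O=C1OC[C@]2(C)CCC[C@@](C)(O[Si](CC)(CC)CC)[C@H]12
F6 | step 12 | 1-[(1R,2R,6R)-2-hydroxy-6-(hydroxymethyl)-2,6-dimethylcyclohexyl]-2-[(1S,5S)-6-methylidene-2-oxobicyclo[3.2.1]oct-3-en-1-yl]ethanone | C=C1[C@@H]2C=CC(=O)[C@@](CC(=O)[C@@H]3[C@](C)(CO)CCC[C@@]3(C)O)(C2)C1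
F7 | step 12 | (1S,5S)-1-{(2R)-2-hydroxy-2-[(1S,2R,6R)-2-hydroxy-6-(hydroxymethyl)-2,6-dimethylcyclohexyl]ethyl}-6-methylidenebicyclo[3.2.1]oct-3-en-2-one | C=C1[C@@H]2C=CC(=O)[C@@](C[C@@H](O)[C@@H]3[C@](C)(CO)CCC[C@@]3(C)O)(C2)C1
F8 | step 18 | lactone 26 with the C9 ketone reduced to the allylic alcohol (hydroxyl syn to the two-carbon bridge) | C=C1[C@@H]2C=C[C@H](O)[C@@](C[C@H]3OC(=O)[C@]4(C)CCC[C@@](C)(O)[C@H]34)(C2)C1
F9 | step 18 | tert-butyldimethylsilyl ether of F8 at C9 | C=C1[C@@H]2C=C[C@H](O[Si](C)(C)C(C)(C)C)[C@@](C[C@H]3OC(=O)[C@]4(C)CCC[C@@](C)(O)[C@H]34)(C2)C1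
F10 | step 18 | 15-ketone of F9 | C=C1[C@@H]2C=C[C@H](O[Si](C)(C)C(C)(C)C)[C@@](C[C@H]3OC(=O)[C@]4(C)CCC[C@@](C)(O)[C@H]34)(C2)C1=O
F11 | step 18 | 15-endo alcohol from F10 | C=C1[C@@H]2C=C[C@H](O[Si](C)(C)C(C)(C)C)[C@@](C[C@H]3OC(=O)[C@]4(C)CCC[C@@](C)(O)[C@H]34)(C2)[C@@H]1O
F12 | step 18 | 15-acetate of F11 | C=C1[C@@H]2C=C[C@H](O[Si](C)(C)C(C)(C)C)[C@@](C[C@H]3OC(=O)[C@]4(C)CCC[C@@](C)(O)[C@H]34)(C2)[C@@H]1OC(C)=O
F13 | step 18 | C9 allylic alcohol corresponding to target 30 | C=C1[C@@H]2C=C[C@H](O)[C@@](C[C@H]3OC(=O)[C@]4(C)CCC[C@@](C)(O)[C@H]34)(C2)[C@@H]1OC(C)=O
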